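The runs were generated by integration for substances that don't exist; the scatter is artificial.

The target may not be the end of the line here. In the grey run the side product reads 0% at 8.00 h but 22% at 50.0 h, and it holds two starting-material units. So read it as target plus starting material giving side product.

| flask | starting material | coupling partner | temperature | remark | time |
|---|---|---|---|---|---|
| red | 8 mM | 14.4 mM | 10 °C | run made earlier |  |
| grey | 32 mM | 14.4 mM | 21 °C | run made earlier |  |
| violet | 16 mM | 22 mM | 10 °C | run made earlier |  |
| north-west | 16 mM | 14.4 mM |  | at 25 °C until 8.0 h, from then on at 5 °C | 40 h |
| north | 16 mM | 14.4 mM | 25 °C |  | 40 h |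
| south | 16 mM | 14.4 mM | 5 °C |  | 40 h |

- red (time / h: target / %, side product / %): 12.0: 8, 0; 30.0: 13, 6; 40.0: 22, 0; 60.0: 25, 4; 96.0: 37, 6
- grey (time / h: target / %, side product / %): 2.50: 3, 0; 8.00: 8, 0; 15.0: 14, 3; 20.0: 14, 4; 30.0: 15, 11; 40.0: 19, 16; 50.0: 19, 22
- violet (time / h: target / %, side product / %): 8.00: 5, 0; 15.0: 13, 3; 30.0: 18, 1; 48.0: 28, 4; 96.0: 40, 13

(readings scatter by 2 percentage points)

- percent here means starting material units held: one side product counts as two
- the numbers in the tables scatter with a standard deviation of 2 percentage points

- the best flask by share of target in all that became target or side product; "all alike" if 1.5 percentage points covers them all (north-west / north / south / all alike)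
- share of target in all that became target or side product, north-west
- share of target in all that became target or side product, north
- share of target in all that became target or side product, south

Both steps then use starting material, so dividing their rates cancels it, and time goes too. The coupling partner becomes the clock, and the equation integrates in closed form. Let x be the part of the partner left and s the selectivity factor, the side step's rate constant over the target step's. Target, in parts of partner charged, is y = (x^s − x)/(1 − s). The share asked is y/(2(1 − x) − y).

At low conversion this gives s from one reading. The last red reading gives 0.675 and the last violet reading 0.827. Carry their mean, s = 0.751, as a reading with scatter.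

Test it on grey, which is warmer. Its last reading leaves 33.3% of the partner, so s predicts 19.0% target, and 19% was read. So within the scatter the s read at 10 °C fits this reading at 21 °C, and I carry it to the three flasks.

Grey at 15.0 h gives the target step 0.940 L mol⁻¹ h⁻¹. Red at 96.0 h gives 0.407 L mol⁻¹ h⁻¹. Treat the two charges in north and south as equal. North at grey's constant keeps 62.4% of its partner, and south at red's constant keeps 79.3%. North is warmer than grey and south colder than red, so I expect north to use more partner than this and south less. At these estimates my reckoning gives north a share of 71.0% and south 84.3%, and I expect north lower, south higher and north-west between.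

The forecast names south, with 84% for north-west, 64% for north and 92% for south: “Cold wins on selectivity”.

The flasks give south as best, with 86.1% for north-west, 68.2% for north and 92.0% for south.

    starting material + coupling partner ⇌ target (K = 1500 L mol⁻¹, k = 1.23 L mol⁻¹ h⁻¹, Ea = 53.0 kJ mol⁻¹, ΔH = −33.0 kJ mol⁻¹)
    starting material + target → side product (k = 0.878 L mol⁻¹ h⁻¹, Ea = 63.0 kJ mol⁻¹)
    2 starting material → homo dimer (k = 0.0990 L mol⁻¹ h⁻¹, Ea = 82.0 kJ mol⁻¹)
    (constants at 25 °C)

The neighbour is north-west with 58 mM of coupling partner, and 84% of that partner is left at 40.0 h. The carried s gives this neighbour a share of 87.9%, and its target comes to 55.6% of the starting material charged. The neighbour itself gives a share of 89.6%, with target at 56.3% and side product at 6.54%.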